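## Retrosynthetic overview (ent-kaurane numbering throughout)

1. Not used: biomimetic C6–C7 cleavage of an intact ent-kaurane, or late ester coupling of pre-made A and C/D halves.
2. The two hindered centres are set last, under kinetic control. C16 comes from exo-face protonation of the C15 enolate. C6 comes from hydride delivery to the convex face of an O-methyl-lactonium ion made from a 6,19-γ-lactone.
3. Ring D: 5-exo α-keto-radical closure C16→C13 onto a C12-chloroalkene. The chlorine steers the regiochemistry and is removed in the same pot.
4. Key step (ring C, quaternary C8, C9): intermolecular Diels–Alder of chloroprene with a spiro 3-propionyl-5,6-dihydropyran-2-one, face-controlled by ring A.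
5. Spiro δ-lactone and C10: Ti(III) epoxide-radical/acrylate lactonisation. Ring A/THF: Cu-catalysed asymmetric conjugate addition. Ring order: A (bought) → THF → δ-lactone → C → D.

Assumption: I read the SMILES literally. 6-OMe is cis to C10 on the THF ring (concave face) and C17 is endo (syn to the C9–C11–C12 bridge). I treat both as contra-steric centres.

## Route

**Step 1**
Reactants: 1, 3-methylcyclohex-2-en-1-one; 2, (chloromethyl)(isopropoxy)dimethylsilane, used as its Grignard reagent (Mg, Et2O, made just before use)
Product: 3, (R)-3-methyl-3-[(isopropoxydimethylsilyl)methyl]-1-(trimethylsilyloxy)cyclohex-1-ene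
Conditions: 2·MgCl (1.3 equiv), Cu(OTf)2 (5 mol %), chiral hydroxyalkyl-imidazolinium (NHC) salt (6 mol %), Et2O, −30 °C; then TMSCl, Et3N, DMPU, → rt
Reagents that add atoms: (isopropoxydimethylsilyl)methylmagnesium chloride, CC(C)O[Si](C)(C)C[Mg]Cl; chlorotrimethylsilane, C[Si](C)(C)Cl
Why: Cu/NHC-catalysed asymmetric conjugate addition of a primary, β-branched Grignard reagent (a hydroxymethyl-anion equivalent) to a β-methyl enone sets quaternary C4 (R, ligand enantiomer chosen accordingly), and silyl trapping fixes the enolate regiochemistry at C5.

**Step 2**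
Reactants: 3; 4, trimethyl orthoformate
Product: 5, (3R)-2-(dimethoxymethyl)-3-methyl-3-[(isopropoxydimethylsilyl)methyl]cyclohexan-1-one (C5 epimers)
Conditions: HC(OMe)3, TMSOTf (10 mol %), CH2Cl2, −78 °C
Reagents that add atoms: trimethyl orthoformate, COC(OC)OC
Why: Mukaiyama-type alkylation of the regiodefined silyl enol ether by the small dimethoxycarbenium ion installs C6 at the aldehyde oxidation level on hindered C5, whose configuration is corrected in step 3.

**Step 3**
Reactants: 5
Product: 6, cis-fused (3aR,7aS)-1-methoxy-3a-methyloctahydroisobenzofuran-7-one (C10 ketone; C6 anomers, inconsequential)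
Conditions: 30 % H2O2, KF, KHCO3, THF/MeOH, rt; then CSA (cat.), MeOH, 40 °C
Reagents that add atoms: hydrogen peroxide, OO (supplies O-19); methanol, CO (degenerate acetal exchange)
Why: Tamao–Kumada oxidation unmasks C19–OH, acid-catalysed transacetalisation closes the THF acetal, and C5 (α to the ketone) equilibrates through the enol to the more stable cis-fused bicycle, as in angular-methyl hydrindan-4-ones, which puts C6 and C19 on the same (α) face.

**Step 4**
Reactants: 6; 7, chloroiodomethane
Product: 8, spiro-epoxide at C10 (C20H2 β, O α expected; configuration inconsequential)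
Conditions: ClCH2I, MeLi·LiBr, THF, −78 °C → rt
Reagents that add atoms: chloroiodomethane, ClCI
Why: In-situ chloromethyllithium adds to the enolisable, β-alkoxy ketone faster than it deprotonates it, and the chlorohydrin alkoxide closes to the epoxide (Matteson-type epoxidation).

**Step 5**
Reactants: 8; 9, 2,2,2-trifluoroethyl acrylate
Product: 10, spiro δ-lactone acetal (4R,5R,10R; C9 β/equatorial, C20 α/axial)
Conditions: Cp2TiCl2, Zn, 2,4,6-collidine·HCl, 9 (5 equiv), THF, rt
Reagents that add atoms: 2,2,2-trifluoroethyl acrylate, C=CC(=O)OCC(F)(F)F (delivers C9–C8–C7=O; CF3CH2O is expelled)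
Why: In this Nugent–RajanBabu reductive epoxide opening/Giese addition/lactonisation, the planar tertiary C10 radical is trapped on the β face, anti to axial C19 and to C6, which sets the spiro centre as 10R.

**Step 6**
Reactants: 10
Product: 11, bis-lactone (6,19-γ-lactone plus 7,20-δ-lactone)
Conditions: Jones reagent, acetone, 0 °C
Reagents that add atoms: water, O (becomes the C6 carbonyl oxygen via the lactol)
Why: Jones oxidation converts the cyclic methyl acetal directly to the γ-lactone, which removes the acid-labile group before the Lewis-acid steps and creates the handle for stereocontrolled reinstallation of C6–OMe.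

**Step 7**
Reactants: 11; 12, N-methoxy-N-methylpropanamide
Product: 13, 8-propionyl δ-lactone (β-keto lactone, C8 epimers/enol)
Conditions: LDA (1.15 equiv), THF, −78 °C; 12, −78 → −20 °C; aq NH4Cl
Reagents that add atoms: N-methoxy-N-methylpropanamide, CCC(=O)N(C)OC
Why: Kinetic deprotonation takes the unhindered C8H2 rather than the tertiary C5–H between two quaternary carbons, and crossed-Claisen acylation with a Weinreb amide stops at the chelated adduct, delivering C15–C17.

**Step 8**
Reactants: 13
Product: 14, spiro 3-propionyl-5,6-dihydropyran-2-one (C8=C9), used crude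
Conditions: PhSeCl, pyridine, CH2Cl2, 0 °C; then 30 % H2O2, 0 °C → rt
Reagents that add atoms: none (PhSe is introduced and expelled)
Why: α-Selenenylation of the 1,3-dicarbonyl followed by selenoxide syn-elimination can only use a C9–H, which gives the doubly activated endocyclic dienophile.

**Step 9 (key step)**
Reactants: 14; 15, chloroprene (2-chlorobuta-1,3-diene)
Product: 16, Diels–Alder adduct (4R,5R,8S,9S,10R): ring C cyclohexene with C12–Cl, C12=C13, and propionyl on C8
Conditions: 15 (10 equiv), ZnCl2 (1.5 equiv), BHT, CH2Cl2, 0 °C → rt, sealed
Reagents that add atoms: chloroprene, C=CC(Cl)=C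
Why: In this chelation-activated normal-demand Diels–Alder, the "para" rule joins the CH2 next to C–Cl to electrophilic C9 (Cl on C12), suprafacial addition makes H9 and C15 cis, and the diene adds to the face syn to C1H2 because the other face is covered by the C6 carbonyl (equatorial on C5, gauche to C9), giving 8S,9S.

**Step 10**
Reactants: 16
Product: 17, 16-bromo ketone (C16 epimers)
Conditions: TMSOTf, Et3N, CH2Cl2, 0 °C; then NBS, NaHCO3, THF, −78 → 0 °C
Reagents that add atoms: N-bromosuccinimide, O=C1CCC(=O)N1Br
Why: C16 is the only enolisable ketone position because C8 is quaternary, so silyl enol ether formation followed by electrophilic bromination is regiospecific and leaves the deactivated vinyl chloride alone.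

**Step 11**
Reactants: 17
Product: 18, pentacyclic keto bis-lactone (13R; mainly 16S, exo-methyl)
Conditions: Bu3SnH (3.5 equiv, syringe pump), AIBN (portions), PhMe (5 mM), 110 °C; KF work-up
Reagents that add atoms: none
Why: In this reductive 5-exo-trig radical cyclisation, the α-keto radical attacks the unsubstituted C13 to give the α-chloro-stabilised C12 radical, so the usual 6-endo leakage to a bicyclo[2.2.2]octane is blocked by Cl; C13 is fixed by the bridge geometry, and excess stannane then reduces the C12–Cl bond.

**Step 12**
Reactants: 18; 19, trimethyloxonium tetrafluoroborate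
Product: 20, 16-epi-ludongnin F (6R,16S)
Conditions: Me3OBF4 (2 equiv), 2,6-di-tert-butyl-4-methylpyridine, 4 Å MS, CH2Cl2, rt; then n-Bu4NBH4 (1.0 equiv), −78 °C; aq NaHCO3 at −78 °C
Reagents that add atoms: trimethyloxonium tetrafluoroborate, C[O+](C)C.F[B-](F)(F)F
Why: Proposed new method: Meerwein O-methylation should select the more basic γ-lactone (the δ-lactone is an α-acyl, doubly neopentyl ester and the ketone forms no stable oxonium), the resulting cyclic dialkoxycarbenium ion is far more electrophilic than C15=O, and borohydride adds to its convex face (syn to H5/C18, anti to C10 with its C9 and C20 branches), leaving OMe cis to C10 (6R); the closest known chemistry is lactonium-salt formation with oxonium salts and hydride capture of dialkoxycarbenium or imidate salts (Borch-type reduction).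

**Step 13**
Reactants: 20
Product: 21, ludongnin F
Conditions: KHMDS (1.2 equiv), THF, −78 → 0 °C; recool to −78 °C, add 2,6-di-tert-butyl-4-methylphenol in THF; pH 7 buffer
Reagents that add atoms: none
Why: In this kinetic enolate protonation at the only acidic C–H, the bulky phenol reaches C16 only from the exo face (syn to C14, anti to the C9–C11–C12 bridge), which places H16 exo and C17 endo (16R), and no later step can epimerise it.

## Compound list

| No. | Name | SMILES | Role |
|---|---|---|---|
| 1 | 3-methylcyclohex-2-en-1-one | CC1=CC(=O)CCC1 | starting material |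
| 2 | (chloromethyl)(isopropoxy)dimethylsilane | CC(C)O[Si](C)(C)CCl | starting material |
| 3 | (R)-silyl enol ether, C4 set | C[Si](C)(C)OC1=C[C@](C)(C[Si](C)(C)OC(C)C)CCC1 | intermediate |
| 4 | trimethyl orthoformate | COC(OC)OC | starting material |
| 5 | α-(dimethoxymethyl) ketone (C5 epimers) | COC(OC)C1C(=O)CCC[C@@]1(C)C[Si](C)(C)OC(C)C | intermediate |
| 6 | cis-fused keto acetal (C6 anomers) | COC1OC[C@]2(C)CCCC(=O)[C@H]12 | intermediate |
| 7 | chloroiodomethane | ClCI | starting material |
| 8 | C10 spiro-epoxide | COC1OC[C@]2(C)CCC[C@@]3(CO3)[C@H]12 | intermediate |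
| 9 | 2,2,2-trifluoroethyl acrylate | C=CC(=O)OCC(F)(F)F | starting material |
| 10 | spiro δ-lactone acetal (10R) | COC1OC[C@]2(C)CCC[C@]3(COC(=O)CC3)[C@H]12 | intermediate |
| 11 | bis-lactone | O=C1OC[C@]2(C)CCC[C@]3(COC(=O)CC3)[C@H]12 | intermediate |
| 12 | N-methoxy-N-methylpropanamide | CCC(=O)N(C)OC | starting material |
| 13 | 8-propionyl β-keto lactone | O=C1OC[C@]2(C)CCC[C@]3(COC(=O)C(C(=O)CC)C3)[C@H]12 | intermediate |
| 14 | spiro 3-propionyl-5,6-dihydropyran-2-one | O=C1OC[C@]2(C)CCC[C@]3(COC(=O)C(C(=O)CC)=C3)[C@H]12 | intermediate |
| 15 | chloroprene | C=CC(Cl)=C | starting material |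
| 16 | Diels–Alder adduct (8S,9S; 12-Cl, Δ12,13) | O=C1OC[C@]2(C)CCC[C@]3(COC(=O)[C@@]4(C(=O)CC)CC=C(Cl)C[C@H]43)[C@H]12 | intermediate |
| 17 | 16-bromo ketone (C16 epimers) | O=C1OC[C@]2(C)CCC[C@]3(COC(=O)[C@@]4(C(=O)C(C)Br)CC=C(Cl)C[C@H]43)[C@H]12 | intermediate |
| 18 | pentacyclic keto bis-lactone (13R,16S major) | O=C1OC[C@]2(C)CCC[C@]3(COC(=O)[C@@]45C[C@@H](CC[C@H]43)[C@H](C)C5=O)[C@H]12 | intermediate |
| 19 | trimethyloxonium tetrafluoroborate | C[O+](C)C.F[B-](F)(F)F | starting material |
| 20 | 16-epi-ludongnin F (6R,16S) | CO[C@@H]1OC[C@]2(C)CCC[C@]3(COC(=O)[C@@]45C[C@@H](CC[C@H]43)[C@H](C)C5=O)[C@H]12 | intermediate |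
| 21 | ludongnin F (4R,5R,6R,8S,9S,10R,13R,16R) | CO[C@@H]1OC[C@]2(C)CCC[C@]3(COC(=O)[C@@]45C[C@@H](CC[C@H]43)[C@@H](C)C5=O)[C@H]12 | target |

## Step count

Total steps: 13 (in-situ Grignard preparation not counted). Longest linear sequence: 13.

## Three steps most likely to fail, with fallbacks

- **Step 12 (chemoselective lactonium formation and hydride capture).** Fallback: abandon kinetic hydride delivery.
  - Omit step 6 and carry methyl acetal 10 through the sequence, running the Diels–Alder thermally.
  - At the end, equilibrate C6 with CSA/MeOH, separate the anomers, and recycle the 6S isomer.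
- **Step 9 (sluggish chloroprene on a neopentyl dienophile).** Fallback: switch to 2-(trimethylsilyloxy)buta-1,3-diene, which should react without a catalyst.
  - Its C12 silyl enol ether then accepts the C16 radical in a polarity-matched 5-exo closure, giving the 12,15-diketone.
  - C12=O is removed through its enol triflate by Pd/formate reduction and then H2.
- **Step 11 (premature reduction, 6-endo closure or incomplete dechlorination).** Fallback: a polar ring-D closure on the butadiene adduct.
  - Epoxidise C12=C13 anti to the axial acyl group.
  - Open the epoxide trans-diaxially (5-exo-tet) at C13 with the C16 potassium enolate.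
  - Remove the 12-OH by Barton–McCombie deoxygenation.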